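**Remarks before the route**

- Correction: ring A of the target carries five oxygens (on C5, C6, C7, C8 and C8a). An acylated phloroglucinol supplies only those on C5, C7 and C8a, so it cannot lead to the 6,8-dimethoxychromone. The C6 and C8 methoxy groups are therefore installed on the benzylated phloroglucinol core (steps 1 and 2) before the acyl group, at a stage without base-sensitive functionality.
- The structures of the alkyne, the carbene complex and the benzannulation product are consistent with the atom mapping of the key step and are kept unchanged. Benzyl on all three masked oxygens (O5, O7, O5') is retained because it allows a single final deprotection.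
- Assumption: 1,3,5-tris(benzyloxy)benzene (1) is treated as a catalogue compound.

## Structural features

The target is a flavone: ring A (benzene) is fused to ring C (4-pyranone) along C4a–C8a, and ring B (benzene) is joined to C2 of ring C by the single bond C2–C1'. Ring A is hexasubstituted with five contiguous oxygens (O1 on C8a, OMe on C8 and C6, OH on C7 and C5). Ring C carries OMe on C3, and ring B is a 4-methoxyhydroquinone with OH on C2' and C5', OMe on C4' and hydrogen only on C3' and C6'. There is no stereocentre, so nothing has to be set or preserved in that respect. Fragile are the ring B hydroquinone of the final product (air oxidation to the quinone), C2 of every 2-unsubstituted or 2-alkynyl chromone on the way (attack by hard nucleophiles with ring opening), and benzyl ethers beside a carbonyl group under Lewis acids. The real difficulty is the differentiation of eight oxygens: on ring A, C6 and C8 must end as OMe while C5 and C7 stay unmaskable, and on ring B the two hydroxyls must be told apart from the methoxy group. The key step exploits ring B itself: C2'–OH and C5'–O are para, C4'–OMe is next to C5', and C3' and C6' are unsubstituted. That is the 4-alkoxyphenol pattern formed when a carbonyl ligand (C2'), an alkoxycarbene carbon (C5'), a 1-methoxyvinyl group (C4', C3') and a terminal alkyne (C6', C1') are joined on chromium.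

## Logic of the disconnections

**24 to 23.** The three O–CH2Ph bonds at O5, O7 and O5' are cut. The phenols cannot be carried free through the organometallic steps, and benzyl is the one group that leaves the four methyl ethers untouched on removal. The gain is a one-step end-game. The demand is a neutral hydrogenolysis that spares C2=C3 and a work-up that keeps the hydroquinone from air.

**23 to 21 and 14.** The bonds C5'–C6', C1'–C2' and C2'–C3' are cut, which removes ring B as a ring; C2' with its oxygen goes back to a carbonyl ligand. The para oxygen pattern of ring B is the reason for cutting here. The gain is large: ring B shrinks to a two-carbon alkyne on the chromone (14) and a three-carbon carbene (21), and its three oxygens arrive already differentiated (free OH, OBn, OMe). The demand is regioselective alkyne insertion, so the alkyne must be terminal, and clean release of the phenol from chromium.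

**21 to 19.** The bond between the carbene carbon and its benzyloxy oxygen is cut, leading back to the acylmetalate 19. The benzyl group cannot be delivered by an oxonium salt, so it comes from the alcohol after activation of the acylate oxygen. The demand is low temperature, because the activated intermediate 20 is thermally labile.

**19 to 15 and 16.** The bond between the carbene carbon and the vinyl carbon is cut. The carbene carbon is a carbonyl ligand of 16 and the 1-methoxyvinyl group is 15 after α-lithiation. Both are bulk chemicals. The demand is strictly anhydrous, oxygen-free handling.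

**14 to 13, then to 11 and 12.** The bond between C2 of the chromone and the alkyne carbon is cut. A palladium-catalysed coupling of a 2-halochromone with the silyl-capped alkyne 12 makes this bond under mild conditions; the silyl group is removed afterwards. The demand is a non-nucleophilic base, since C2 of 11 and the enynone of 13 and 14 accept nucleophiles.

**11 to 9.** The C2–I bond is replaced by C2–H. C2–H is the only acidic ring hydrogen of 9, so metalation needs no directing effort. The demand is a base that does not add to the pyranone.

**9 to 7.** The bonds O1–C2 and C2–C3 are cut; C2 is a one-carbon unit at the formate oxidation level. This reduces the chromone to an ortho-hydroxyaryl ketone that already holds C3 with its methoxy group. The demand is condensation at a methylene flanked by a hindered ketone.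

**7 to 6.** One O–benzyl bond ortho to the ketone is re-formed in the retrosynthetic sense. Because 6 is symmetric, either ortho benzyl ether leads to 7. The demand is a reagent that uses carbonyl chelation and stops after one cleavage.

**6 to 3 and 4.** The bond C4a–C4 is cut. The only free ring carbon of 3 is flanked by two alkoxy groups and para to a third, so it is a strong nucleophile, and 4 supplies C4, C3 and the 3-methoxy group. The demand is acylation without a metal halide Lewis acid, to keep the benzyl ethers.

**3 to 2, then to 1.** The two C–OMe bonds (future C6–O and C8–O) are cut back to C–Br and then C–H. This is the point at which the two missing ring A oxygens are added. The threefold symmetry of 1 makes any dibromination pattern the right one. The demand is a double aryl C–O coupling at carbons flanked by two alkoxy groups.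

## Other disconnections considered

**Alternative 1:** The cut is the O1–C8a bond of ring C.

- Forward key step: the hydroquinone diketone A2, 1-[2,5-dihydroxy-3-methoxy-4-(methoxymethoxy)phenyl]-2-methoxy-3-[4-methoxy-2,5-bis(methoxymethoxy)phenyl]propane-1,3-dione, would be oxidised by Ag2O (monovalent silver) to the 2-acylbenzoquinone. Its ring carbon next to the acyl group, the future C8a, is then an electrophile. The enol oxygen of the ring B carbonyl would add there in a 6-endo oxa-Michael closure, and tautomerisation would give the 5,8-dihydroxychromone A1, 5,8-dihydroxy-3,6-dimethoxy-7-(methoxymethoxy)-2-[4-methoxy-2,5-bis(methoxymethoxy)phenyl]-4H-chromen-4-one.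
- In its favour: O1 is delivered in the key step, so ring A of A2 needs only four oxygens. On the ring A oxygenation problem this alternative is the better plan. Ring B enters complete as an aroyl unit, no stoichiometric chromium carbonyl or carbon monoxide is involved, and the chelated 5-OH and free 8-OH of A1 are naturally distinguished.
- Against it here: A1 is not yet at the substitution pattern of the target. O8 must be methylated selectively and three acetals removed, two operations after the key step against one in the chosen plan. The quinone carries OMe and OCH2OMe groups, which are vinylogous esters; they lower the electrophilicity at C8a and offer addition–elimination sites. A1 is itself a hydroquinone that the oxidant could take on to the chromone-5,8-quinone. A2 needs a free hydroquinone beside three acid-labile acetals and an enolisable 2-methoxy-1,3-diketone.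
- Comparison: structurally it closes ring C from two intact benzene rings, whereas the chosen plan keeps rings A and C and builds ring B. Mechanistically it is one ionic conjugate addition, arguably more predictable than an organometallic cascade, but it hinges on a chemoselective oxidation. The overall step count should be similar, with a longer end-game.

**Alternative 2:** The cuts are C3–C4 and C2=C3, with C3 and its methoxy group supplied by methoxymethylenetriphenylphosphorane A5.

- Forward key step: the O-aroylsalicyloyl chloride A4, 2,4-bis(benzyloxy)-6-{[2,5-bis(benzyloxy)-4-methoxybenzoyl]oxy}-3,5-dimethoxybenzoyl chloride, would acylate one equivalent of A5. The second equivalent would deprotonate the phosphonium salt to the acyl ylide (C3–C4). On heating, this ylide would olefinate the neighbouring aryl ester carbonyl (C2=C3) with loss of triphenylphosphine oxide and close ring C as the tetrabenzyl flavone A3, 5,7-bis(benzyloxy)-2-[2,5-bis(benzyloxy)-4-methoxyphenyl]-3,6,8-trimethoxy-4H-chromen-4-one.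
- In its favour: intramolecular ester olefination by acyl ylides is an established chromone synthesis. The plan is fully convergent (two benzoic acid halves and one carbon) and uses no chromium. A3 reaches the target by the same single hydrogenolysis, so the end-game is equal; it is slightly better in that no free phenol is carried.
- Against it here: A4 contains the same fully oxygenated ring A, so nothing is saved there. Its acid chloride sits between a benzyloxy and an aroyloxy group, hindered and open to acyl transfer. A5 is a non-stabilised, strongly basic ylide that could attack the aryl ester instead. The closing Wittig step engages a hindered ester carbonyl with a stabilised ylide and would need forcing conditions.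
- Comparison: on convergence and on the familiarity of each bond-forming event this alternative is at least the equal of the chosen plan, and its step count should be similar. The chosen plan has the advantage that ring B needs no separate synthesis and that no activated carboxyl group has to be carried on the hexasubstituted ring A.

**Alternative 3:** The cuts are C8a–O1, C4a–C4 and O1–C2.

- Forward key step: CsF would release the aryne from the silyl triflate A7, 3,5-bis(benzyloxy)-4-methoxy-2-(trimethylsilyl)phenyl trifluoromethanesulfonate. The carboxylate of A8, (2E)-3-[2,5-bis(benzyloxy)-4-methoxyphenyl]-3-chloro-2-methoxyprop-2-enoic acid, would add through oxygen at the future C8a. The aryl anion at C4a would attack the carboxyl carbon, and collapse would transfer the acyl group to carbon (a formal insertion into the acid C–O bond). The phenoxide would then displace chloride at C2 by addition–elimination and close ring C as A6, 5,7-bis(benzyloxy)-2-[2,5-bis(benzyloxy)-4-methoxyphenyl]-3,6-dimethoxy-4H-chromen-4-one.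
- In its favour: three bonds and one ring form in one flask, which equals the bond economy of the chosen key step. It is free of transition metals. The regiochemistry is supported by the usual bias of 3-alkoxyarynes (the nucleophile adds to the carbon remote from the alkoxy group). The aryne precursor carries only three ring oxygens, simpler than ring A of the chosen route.
- Against it here: A6 lacks the C8 oxygen. It would have to be introduced afterwards, for example by bromination of the one free ring A position and copper-mediated methoxylation, giving at least three operations after the key step against one. A7 and the geometrically defined A8 each need several steps. Simple protonation of the aryl anion to the aryl ester competes with acyl transfer.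
- Comparison: the chosen plan has the complete oxygen pattern in place before its key step and the shorter end-game. The alternative is equal in bonds formed and better in avoiding chromium, but it is clearly longer overall.

Key step: step 11

## Route

**Step 1**
Reactants: 1 1,3,5-tris(benzyloxy)benzene
Product: 2 1,3,5-tris(benzyloxy)-2,4-dibromobenzene
Conditions: NBS (2.05 equiv), CH2Cl2, −10 °C to rt, dark
Reagents that add atoms: N-bromosuccinimide, O=C1CCC(=O)N1Br
Why: Electrophilic aromatic bromination; every ring CH of 1 is ortho/para to three benzyloxy groups, so ring bromination should outrun benzylic bromination, and stoichiometry plus the deactivation by two bromines should hold the reaction at the dibromide (any pattern is the same compound by symmetry).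

**Step 2**
Reactants: 2 1,3,5-tris(benzyloxy)-2,4-dibromobenzene
Product: 3 1,3,5-tris(benzyloxy)-2,4-dimethoxybenzene
Conditions: NaOMe (10 equiv), CuBr (0.4 equiv), MeOH–DMF, 110 °C
Reagents that add atoms: sodium methoxide, C[O-].[Na+]
Why: Ullmann-type copper-catalysed methoxylation of aryl bromides, a known exchange for bromides flanked by two alkoxy groups in polymethoxyarene and polymethoxyflavone chemistry; benzyl ethers are inert to methoxide and 2 has no base-sensitive group.

**Step 3**
Reactants: 3 1,3,5-tris(benzyloxy)-2,4-dimethoxybenzene, 4 methoxyacetic acid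
Product: 6 1-[2,4,6-tris(benzyloxy)-3,5-dimethoxyphenyl]-2-methoxyethan-1-one, via mixed trifluoroacetic anhydride 5 (not isolated)
Conditions: (CF3CO)2O (1.5 equiv), CH2Cl2, 0 °C to rt
Reagents that add atoms: none
Why: Friedel–Crafts acylation through the mixed anhydride 5; the single free ring carbon of 3 is activated like a 1,3,5-trialkoxybenzene, a class acylated this way without a metal halide Lewis acid, so the benzyl ethers should survive.

**Step 4**
Reactants: 6 1-[2,4,6-tris(benzyloxy)-3,5-dimethoxyphenyl]-2-methoxyethan-1-one
Product: 7 1-[2,4-bis(benzyloxy)-6-hydroxy-3,5-dimethoxyphenyl]-2-methoxyethan-1-one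
Conditions: MgBr2·OEt2 (1.5 equiv), toluene–Et2O, 70 °C; then 1 M HCl
Reagents that add atoms: none
Why: Chelation-controlled cleavage of a benzyl ether ortho to an aryl ketone; magnesium held between the carbonyl and the flanking ether oxygen activates only those O–benzyl bonds toward bromide, the two are equivalent by symmetry, and the magnesium phenoxide formed should protect the second from cleavage.

**Step 5**
Reactants: 7 1-[2,4-bis(benzyloxy)-6-hydroxy-3,5-dimethoxyphenyl]-2-methoxyethan-1-one
Product: 9 5,7-bis(benzyloxy)-3,6,8-trimethoxy-4H-chromen-4-one, via enaminone 8 (not isolated)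
Conditions: Me2NCH(OMe)2 (2 equiv), toluene, 90 °C; then 2 M HCl, CH2Cl2, rt
Reagents that add atoms: N,N-dimethylformamide dimethyl acetal, COC(OC)N(C)C
Why: Enaminone route to 2-unsubstituted chromones; the acetal condenses at the ketone methylene to give 8, and acid induces conjugate addition of the phenol and loss of dimethylamine (6-endo addition–elimination), the reagent carbon becoming C2.

**Step 6**
Reactants: 9 5,7-bis(benzyloxy)-3,6,8-trimethoxy-4H-chromen-4-one
Product: 11 5,7-bis(benzyloxy)-2-iodo-3,6,8-trimethoxy-4H-chromen-4-one, via chromon-2-ylzinc chloride 10 (not isolated)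
Conditions: TMPZnCl·LiCl (1.3 equiv), THF, 25 °C; then I2, 0 °C; aq. Na2S2O3
Reagents that add atoms: iodine, II
Why: Directed zincation of the chromone C2–H with a hindered zinc amide, then iodinolysis of the C–Zn bond; C2–H is the only ring hydrogen of the bicycle (ring A is fully substituted, C3 bears OMe), and the zinc amide tolerates the pyranone carbonyl that lithium amides would attack.

**Step 7**
Reactants: 11 5,7-bis(benzyloxy)-2-iodo-3,6,8-trimethoxy-4H-chromen-4-one, 12 ethynyltrimethylsilane
Product: 13 5,7-bis(benzyloxy)-3,6,8-trimethoxy-2-[(trimethylsilyl)ethynyl]-4H-chromen-4-one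
Conditions: PdCl2(PPh3)2 (3 mol %), CuI (5 mol %), Et3N, THF, rt
Reagents that add atoms: none
Why: Sonogashira coupling; the 2-iodochromone is a vinylogous acyl iodide that should undergo oxidative addition at room temperature, and a tertiary amine is chosen because a secondary amine would displace iodide at C2.

**Step 8**
Reactants: 13 5,7-bis(benzyloxy)-3,6,8-trimethoxy-2-[(trimethylsilyl)ethynyl]-4H-chromen-4-one
Product: 14 5,7-bis(benzyloxy)-2-ethynyl-3,6,8-trimethoxy-4H-chromen-4-one
Conditions: Bu4NF (1.1 equiv), AcOH (1.2 equiv), THF, 0 °C
Reagents that add atoms: none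
Why: Fluoride-induced protodesilylation of an alkynylsilane; the acetic acid buffer keeps the medium non-basic so that the conjugated enynone is not attacked by alkoxide or hydroxide.

**Step 9**
Reactants: 15 methyl vinyl ether, 16 chromium hexacarbonyl Cr(CO)6
Product: 19 tetramethylammonium pentacarbonyl[(1-methoxyethenyl)oxidomethylidene]chromate, via 1-methoxyvinyllithium 17 (not isolated), via lithium acylchromate 18 (not isolated)
Conditions: t-BuLi, THF–pentane, −78 to 0 °C; Cr(CO)6, Et2O–THF, −78 °C to rt; then Me4NBr, degassed H2O
Reagents that add atoms: tetramethylammonium bromide, C[N+](C)(C)C.[Br-]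
Why: Fischer synthesis of an acylmetalate: α-lithiation of the enol ether, addition of the vinyllithium to a carbonyl ligand of Cr(CO)6, and cation exchange to the tetramethylammonium salt, which is a storable solid and is acylated cleanly at oxygen.

**Step 10**
Reactants: 19 tetramethylammonium pentacarbonyl[(1-methoxyethenyl)oxidomethylidene]chromate
Product: 21 pentacarbonyl[benzyloxy(1-methoxyethenyl)carbene]chromium, via acetoxycarbene complex 20 (not isolated)
Conditions: AcBr, CH2Cl2, −40 °C; then BnOH, −40 to −10 °C
Reagents that add atoms: benzyl alcohol, OCc1ccccc1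
Why: O-Acylation of the acylmetalate gives the strongly electrophilic acetoxycarbene 20, and addition–elimination of the alcohol at the carbene carbon replaces acetate; this is the usual entry to alkoxycarbene complexes whose alkoxy group is not available from an oxonium salt.

**Step 11**
Reactants: 21 pentacarbonyl[benzyloxy(1-methoxyethenyl)carbene]chromium, 14 5,7-bis(benzyloxy)-2-ethynyl-3,6,8-trimethoxy-4H-chromen-4-one
Product: 23 5,7-bis(benzyloxy)-2-[5-(benzyloxy)-2-hydroxy-4-methoxyphenyl]-3,6,8-trimethoxy-4H-chromen-4-one, via tricarbonylchromium arene complex 22 (not isolated)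
Conditions: 21 (1.5 equiv), degassed THF (0.05 M), Ar, 50 °C; then air, EtOAc, rt
Reagents that add atoms: none
Why: Thermal loss of one cis carbonyl ligand from 21 frees a site at which 14 binds and inserts into the Cr=C bond, its unsubstituted carbon joining the carbene carbon (C5'–C6'). Insertion of a carbonyl ligand into the new vinylcarbene gives a chromium-bound dienylketene whose ketene carbon is attached to the chromonyl-bearing carbon (C1'–C2'). A six-electron electrocyclic closure between the ketene carbon and the CH2 terminus (C2'–C3') forms ring B as a cyclohexadienone; enolisation gives the phenol held as the Cr(CO)3 complex 22, and air then removes the metal. The closest known reaction type is the Dötz benzannulation of alkenyl(alkoxy)carbene chromium complexes with terminal alkynes to 4-alkoxyphenols. The one ring closed is a six-membered carbocycle formed by 6π electrocyclisation, and no stereocentre is created. The selectivity needed is the regiochemistry of alkyne insertion; the terminal alkyne secures it, because the hydrogen-bearing carbon bonds to the carbene carbon and the bulky chromonyl carbon ends next to the carbonyl-derived carbon, ortho to the new hydroxyl. An alkenyl carbene has no competing path to indenes, and THF favours the phenol over cyclobutenone formation. The three ring B oxygens are thereby placed and differentiated in one operation: C2'–OH free, C5'–OBn from the carbene oxygen, C4'–OMe from the vinyl group.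

**Step 12**
Reactants: 23 5,7-bis(benzyloxy)-2-[5-(benzyloxy)-2-hydroxy-4-methoxyphenyl]-3,6,8-trimethoxy-4H-chromen-4-one
Product: 24 5,7,2',5'-tetrahydroxy-3,6,8,4'-tetramethoxyflavone
Conditions: H2 (1 atm), Pd/C (palladium metal on carbon), EtOAc–MeOH, rt; filtration and evaporation under Ar
Reagents that add atoms: none
Why: Hydrogenolysis of three aryl benzyl ethers over palladium; the four methyl ethers and the pyranone double bond should be untouched at one atmosphere and room temperature, and exclusion of air during isolation protects the hydroquinone.

## Compound list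

1 | 1,3,5-tris(benzyloxy)benzene | C(Oc1cc(OCc2ccccc2)cc(OCc2ccccc2)c1)c1ccccc1 | starting material
2 | 1,3,5-tris(benzyloxy)-2,4-dibromobenzene | Brc1c(OCc2ccccc2)cc(OCc2ccccc2)c(Br)c1OCc1ccccc1 | intermediate
3 | 1,3,5-tris(benzyloxy)-2,4-dimethoxybenzene | COc1c(OCc2ccccc2)cc(OCc2ccccc2)c(OC)c1OCc1ccccc1 | intermediate
4 | methoxyacetic acid | COCC(=O)O | starting material
5 | methoxyacetic trifluoroacetic anhydride (mixed anhydride) | COCC(=O)OC(=O)C(F)(F)F | intermediate (not isolated)
6 | 1-[2,4,6-tris(benzyloxy)-3,5-dimethoxyphenyl]-2-methoxyethan-1-one | COCC(=O)c1c(OCc2ccccc2)c(OC)c(OCc2ccccc2)c(OC)c1OCc1ccccc1 | intermediate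
7 | 1-[2,4-bis(benzyloxy)-6-hydroxy-3,5-dimethoxyphenyl]-2-methoxyethan-1-one | COCC(=O)c1c(O)c(OC)c(OCc2ccccc2)c(OC)c1OCc1ccccc1 | intermediate
8 | (2Z)-1-[2,4-bis(benzyloxy)-6-hydroxy-3,5-dimethoxyphenyl]-3-(dimethylamino)-2-methoxyprop-2-en-1-one (enaminone) | CN(C)/C=C(\OC)C(=O)c1c(O)c(OC)c(OCc2ccccc2)c(OC)c1OCc1ccccc1 | intermediate (not isolated)
9 | 5,7-bis(benzyloxy)-3,6,8-trimethoxy-4H-chromen-4-one | COc1coc2c(OC)c(OCc3ccccc3)c(OC)c(OCc3ccccc3)c2c1=O | intermediate
10 | [5,7-bis(benzyloxy)-3,6,8-trimethoxy-4-oxo-4H-chromen-2-yl]zinc chloride, LiCl adduct | COc1c([Zn]Cl)oc2c(OC)c(OCc3ccccc3)c(OC)c(OCc3ccccc3)c2c1=O.[Li+].[Cl-] | intermediate (not isolated)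
11 | 5,7-bis(benzyloxy)-2-iodo-3,6,8-trimethoxy-4H-chromen-4-one | COc1c(I)oc2c(OC)c(OCc3ccccc3)c(OC)c(OCc3ccccc3)c2c1=O | intermediate
12 | ethynyltrimethylsilane | C#C[Si](C)(C)C | starting material
13 | 5,7-bis(benzyloxy)-3,6,8-trimethoxy-2-[(trimethylsilyl)ethynyl]-4H-chromen-4-one | COc1c(C#C[Si](C)(C)C)oc2c(OC)c(OCc3ccccc3)c(OC)c(OCc3ccccc3)c2c1=O | intermediate
14 | 5,7-bis(benzyloxy)-2-ethynyl-3,6,8-trimethoxy-4H-chromen-4-one | C#Cc1oc2c(OC)c(OCc3ccccc3)c(OC)c(OCc3ccccc3)c2c(=O)c1OC | intermediate
15 | methyl vinyl ether | COC=C | starting material
16 | chromium hexacarbonyl, Cr(CO)6 | O=C=[Cr](=C=O)(=C=O)(=C=O)(=C=O)=C=O | starting material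
17 | 1-methoxyvinyllithium | [Li]C(=C)OC | intermediate (not isolated)
18 | lithium pentacarbonyl[(1-methoxyethenyl)oxidomethylidene]chromate | [Li+].C=C(OC)C([O-])=[Cr](=C=O)(=C=O)(=C=O)(=C=O)=C=O | intermediate (not isolated)
19 | tetramethylammonium pentacarbonyl[(1-methoxyethenyl)oxidomethylidene]chromate | C[N+](C)(C)C.C=C(OC)C([O-])=[Cr](=C=O)(=C=O)(=C=O)(=C=O)=C=O | intermediate
20 | pentacarbonyl[acetoxy(1-methoxyethenyl)carbene]chromium | C=C(OC)C(OC(C)=O)=[Cr](=C=O)(=C=O)(=C=O)(=C=O)=C=O | intermediate (not isolated)
21 | pentacarbonyl[benzyloxy(1-methoxyethenyl)carbene]chromium | C=C(OC)C(OCc1ccccc1)=[Cr](=C=O)(=C=O)(=C=O)(=C=O)=C=O | intermediate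
22 | tricarbonylchromium complex of 23, metal bound η6 to ring B (the arene–metal bonding is written as a dot) | COc1cc(O)c(-c2oc3c(OC)c(OCc4ccccc4)c(OC)c(OCc4ccccc4)c3c(=O)c2OC)cc1OCc1ccccc1.O=C=[Cr](=C=O)=C=O | intermediate (not isolated)
23 | 5,7-bis(benzyloxy)-2-[5-(benzyloxy)-2-hydroxy-4-methoxyphenyl]-3,6,8-trimethoxy-4H-chromen-4-one | COc1cc(O)c(-c2oc3c(OC)c(OCc4ccccc4)c(OC)c(OCc4ccccc4)c3c(=O)c2OC)cc1OCc1ccccc1 | intermediate
24 | 5,7,2',5'-tetrahydroxy-3,6,8,4'-tetramethoxyflavone (5,7-dihydroxy-2-(2,5-dihydroxy-4-methoxyphenyl)-3,6,8-trimethoxy-4H-chromen-4-one) | COc1cc(O)c(-c2oc3c(OC)c(O)c(OC)c(O)c3c(=O)c2OC)cc1O | target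

## Step count and least certain steps

Total: 12 steps. Longest linear sequence: 10 steps (steps 1 to 8, 11 and 12, from 1). The carbene branch (steps 9 and 10) joins at step 11.

**Step 11 (key step).** The alkyne of 14 is electron-poor and conjugated, so insertion may be slow and thermal decay or oligomerisation of 21 may outrun benzannulation. Ring closure may also divert to a cyclobutenone or furan-type product, and the 4-benzyloxyphenol may be over-oxidised to the quinone during aerobic decomplexation. The fallback gives up the annulation and attaches ring B intact. It sets out from 9, which is zincated to 10 as in step 6. Commercial methoxyhydroquinone would be O-benzylated twice (BnBr, K2CO3, DMF) to 1,4-bis(benzyloxy)-2-methoxybenzene F1 and iodinated para to the methoxy group (N-iodosuccinimide, MeCN) to 1,4-bis(benzyloxy)-2-iodo-5-methoxybenzene F2. Negishi coupling of 10 with F2 (Pd(PPh3)4, zerovalent palladium, THF, 50 °C) should give 5,7-bis(benzyloxy)-2-[2,5-bis(benzyloxy)-4-methoxyphenyl]-3,6,8-trimethoxy-4H-chromen-4-one F3. Hydrogenolysis as in step 12 returns to the route at 24.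

**Step 2.** Reductive loss of bromine may compete with C–O bond formation at carbons flanked by two benzyloxy groups, and the second exchange may stall. The fallback sets out from 2 and replaces copper catalysis by stepwise oxidation of carbon–metal bonds. Bromine–lithium exchange (n-BuLi, THF, −78 °C), trapping with B(OMe)3 and oxidation (H2O2, NaOH) should give 2,4,6-tris(benzyloxy)-3-bromophenol F4. Methylation (MeI, K2CO3, acetone) gives 1,3,5-tris(benzyloxy)-2-bromo-4-methoxybenzene F5. A second exchange, borylation and oxidation gives 2,4,6-tris(benzyloxy)-3-methoxyphenol F6, and a second methylation returns to the route at 3.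

**Step 3.** The acid set free may cause loss of benzyl groups with C-benzylation of the still free ring position. Acylation at a carbon between two benzyloxy groups may also be sluggish, with competing trifluoroacetylation. The fallback sets out from 3 and builds the ketone in stages. Vilsmeier–Haack formylation (POCl3, DMF) should give 2,4,6-tris(benzyloxy)-3,5-dimethoxybenzaldehyde F7. Addition of methoxymethyllithium (from MeOCH2SnBu3 and n-BuLi, THF, −78 °C) gives racemic 1-[2,4,6-tris(benzyloxy)-3,5-dimethoxyphenyl]-2-methoxyethan-1-ol F8. Dess–Martin oxidation returns to the route at 6.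

**Step 6.** The amide base or the organozinc may add at C2 and open the pyranone, or metalation may be incomplete because the base is held at the C4 carbonyl. The fallback sets out from 7 and brings in the C2 substituent with the ring closure, bypassing steps 5 to 8. Kostanecki–Robinson condensation (Ac2O, NaOAc, 160 °C) should give 5,7-bis(benzyloxy)-3,6,8-trimethoxy-2-methyl-4H-chromen-4-one F9. Riley oxidation of the activated methyl group (SeO2, dioxane, reflux) gives 5,7-bis(benzyloxy)-3,6,8-trimethoxy-4-oxo-4H-chromene-2-carbaldehyde F10. Ohira–Bestmann homologation (dimethyl (1-diazo-2-oxopropyl)phosphonate, K2CO3, MeOH, 0 °C) returns to the route at 14.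

**Step 10.** The acetoxycarbene 20 may decompose before alcoholysis, and benzyl alcohol may add in conjugate fashion to the carbene-activated enol ether double bond. The fallback sets out from 19 and alkylates the acylate oxygen directly. Benzyl trifluoromethanesulfonate F11 would be generated at −78 °C in CH2Cl2 from benzyl alcohol, trifluoromethanesulfonic anhydride and 2,6-di-tert-butyl-4-methylpyridine, and 19 added to it. This returns to the route at 21.

## Further compounds

F1 | step 11 | 1,4-bis(benzyloxy)-2-methoxybenzene | COc1cc(OCc2ccccc2)ccc1OCc1ccccc1
F2 | step 11 | 1,4-bis(benzyloxy)-2-iodo-5-methoxybenzene | COc1cc(OCc2ccccc2)c(I)cc1OCc1ccccc1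
F3 | step 11 | 5,7-bis(benzyloxy)-2-[2,5-bis(benzyloxy)-4-methoxyphenyl]-3,6,8-trimethoxy-4H-chromen-4-one | COc1cc(OCc2ccccc2)c(-c2oc3c(OC)c(OCc4ccccc4)c(OC)c(OCc4ccccc4)c3c(=O)c2OC)cc1OCc1ccccc1
F4 | step 2 | 2,4,6-tris(benzyloxy)-3-bromophenol | Oc1c(OCc2ccccc2)cc(OCc2ccccc2)c(Br)c1OCc1ccccc1
F5 | step 2 | 1,3,5-tris(benzyloxy)-2-bromo-4-methoxybenzene | COc1c(OCc2ccccc2)cc(OCc2ccccc2)c(Br)c1OCc1ccccc1
F6 | step 2 | 2,4,6-tris(benzyloxy)-3-methoxyphenol | COc1c(OCc2ccccc2)cc(OCc2ccccc2)c(O)c1OCc1ccccc1
F7 | step 3 | 2,4,6-tris(benzyloxy)-3,5-dimethoxybenzaldehyde | O=Cc1c(OCc2ccccc2)c(OC)c(OCc2ccccc2)c(OC)c1OCc1ccccc1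
F8 | step 3 | racemic 1-[2,4,6-tris(benzyloxy)-3,5-dimethoxyphenyl]-2-methoxyethan-1-ol | COCC(O)c1c(OCc2ccccc2)c(OC)c(OCc2ccccc2)c(OC)c1OCc1ccccc1
F9 | step 6 | 5,7-bis(benzyloxy)-3,6,8-trimethoxy-2-methyl-4H-chromen-4-one | COc1c(C)oc2c(OC)c(OCc3ccccc3)c(OC)c(OCc3ccccc3)c2c1=O
F10 | step 6 | 5,7-bis(benzyloxy)-3,6,8-trimethoxy-4-oxo-4H-chromene-2-carbaldehyde | COc1c(C=O)oc2c(OC)c(OCc3ccccc3)c(OC)c(OCc3ccccc3)c2c1=O
F11 | step 10 | benzyl trifluoromethanesulfonate | O=S(=O)(OCc1ccccc1)C(F)(F)F
A1 | alternative 1 | 5,8-dihydroxy-3,6-dimethoxy-7-(methoxymethoxy)-2-[4-methoxy-2,5-bis(methoxymethoxy)phenyl]-4H-chromen-4-one | COc1cc(OCOC)c(-c2oc3c(O)c(OCOC)c(OC)c(O)c3c(=O)c2OC)cc1OCOC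
A2 | alternative 1 | 1-[2,5-dihydroxy-3-methoxy-4-(methoxymethoxy)phenyl]-2-methoxy-3-[4-methoxy-2,5-bis(methoxymethoxy)phenyl]propane-1,3-dione | COCOc1c(OC)c(O)c(C(=O)C(OC)C(=O)c2cc(OCOC)c(OC)cc2OCOC)cc1O
A3 | alternative 2 | 5,7-bis(benzyloxy)-2-[2,5-bis(benzyloxy)-4-methoxyphenyl]-3,6,8-trimethoxy-4H-chromen-4-one | COc1cc(OCc2ccccc2)c(-c2oc3c(OC)c(OCc4ccccc4)c(OC)c(OCc4ccccc4)c3c(=O)c2OC)cc1OCc1ccccc1
A4 | alternative 2 | 2,4-bis(benzyloxy)-6-{[2,5-bis(benzyloxy)-4-methoxybenzoyl]oxy}-3,5-dimethoxybenzoyl chloride | COc1cc(OCc2ccccc2)c(C(=O)Oc2c(OC)c(OCc3ccccc3)c(OC)c(OCc3ccccc3)c2C(=O)Cl)cc1OCc1ccccc1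
A5 | alternative 2 | methoxymethylenetriphenylphosphorane | COC=P(c1ccccc1)(c1ccccc1)c1ccccc1
A6 | alternative 3 | 5,7-bis(benzyloxy)-2-[2,5-bis(benzyloxy)-4-methoxyphenyl]-3,6-dimethoxy-4H-chromen-4-one | COc1cc(OCc2ccccc2)c(-c2oc3cc(OCc4ccccc4)c(OC)c(OCc4ccccc4)c3c(=O)c2OC)cc1OCc1ccccc1
A7 | alternative 3 | 3,5-bis(benzyloxy)-4-methoxy-2-(trimethylsilyl)phenyl trifluoromethanesulfonate | COc1c(OCc2ccccc2)cc(OS(=O)(=O)C(F)(F)F)c([Si](C)(C)C)c1OCc1ccccc1
A8 | alternative 3 | (2E)-3-[2,5-bis(benzyloxy)-4-methoxyphenyl]-3-chloro-2-methoxyprop-2-enoic acid | OC(=O)/C(OC)=C(\Cl)c1cc(OCc2ccccc2)c(OC)cc1OCc1ccccc1
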